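Per molar of reagent and per minute, the loss of starting material can be read by a bench habit: freeze the reagent at its charge, treat the loss as pseudo-first-order, and divide the logarithm of the fall by reagent charge and time.

| flask | starting material | reagent | capture agent | temperature | remark | time |
|---|---|---|---|---|---|---|
| gamma | 0.38 M | 1.5 equiv | 0.57 M | 10 °C | run made earlier |  |
| eta | 0.85 M | 1.5 equiv | 0.57 M | 43 °C | run made earlier |  |
| elm | 0.57 M | 1.50 equiv | 0.570 M | −5 °C |  | 20 min |
| cedar | 0.57 M | 1.50 equiv | 0.570 M | 55 °C |  | 20 min |
| larch | 0.57 M | 1.50 equiv | 0.570 M | 25 °C |  | 20 min |

gamma run (percent of the starting material charged)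

| time / min | target / % | starting material / % |
|---|---|---|
| 2.00 | 0.1 | 91.9 |
| 4.00 | 0.3 | 83.3 |
| 6.00 | 0.3 | 78.2 |
| 8.00 | 0.1 | 71.5 |

eta run (percent of the starting material charged)

| time / s | target / % | starting material / % |
|---|---|---|
| 12.0 | 0 | 63.9 |
| 30.0 | 2.1 | 38.5 |
| 60.0 | 3.6 | 22.0 |
| 80.0 | 5.6 | 14.8 |

(readings scatter by 0.5 percentage points)

1. the flask that comes out highest in amount of target, in percent of the starting material charged, or "all alike" when all lie within 1.5 percentage points (elm / cedar / larch / all alike)
2. target at the end, in percent of the starting material charged, elm
3. target at the end, in percent of the starting material charged, cedar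
4. target at the end, in percent of the starting material charged, larch

The gamma run at its last reading gives a constant of 0.0736 /M/min, and the eta run at its first reading gives 1.76 /M/min; together these two readings give an activation energy of about 71.6 kJ/mol.

The border comes from the charge. At 1.5 equiv, each percent of starting material lost takes 0.667 percent of the reagent charge, so the frozen value drifts. At the last eta reading the same constant, read with the reagent still frozen, has sunk to 0.640 of its value at the first reading, so here the habit is trusted up to about the 36.1% lost at that first eta reading, an exposure of 0.448.

For elm this reckoning extrapolates the constant to 0.0134 /M/min. The frozen exposure, that constant times reagent charge times time, is 0.230, so elm should keep 79.5% of its starting material, a loss smaller than the border. The exposure of elm is also lower than that of the gamma run at its last reading, and the target read in the gamma run stood at 0.3% or less, so this reckoning of my own puts elm's target below the scatter of 0.5 percentage points. Larch and cedar reach exposures of 5.81 and 81.3, past the border, so this reckoning offers no estimate for those flasks.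

The forecast names cedar as highest, with 0.1% for elm, 60% for cedar and 12% for larch; of cedar it says “so I discount cedar and keep its range wide”.

The flasks give 0.131% in elm, 17.2% in cedar and 6.81% in larch, so cedar is highest; cedar lies 43 points under the forecast, with 78.8% of its charge as trapped intermediate.

    starting material + reagent → intermediate A (k = 0.390 /M/min, Ea = 73.0 kJ/mol)
    intermediate A ⇌ intermediate B (K = 0.130, k = 0.0200 /min, Ea = 92.0 kJ/mol, ΔH = −38.0 kJ/mol)
    reagent + intermediate A → target (k = 0.0220 /M/min, Ea = 73.0 kJ/mol)
    2 reagent → self-condensation product (k = 0.0110 /M/min, Ea = 82.0 kJ/mol)
    capture agent + intermediate A → trapped intermediate (k = 0.100 /M/min, Ea = 54.0 kJ/mol)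
    (constants at 25 °C)

Elm keeps 80% of its starting material and 86% of its reagent. The neighbour of elm with 0.23 M of starting material, at the same equivalents, temperature and time, has its exposure scaled with the reagent charge to 0.0927, which leaves 91.1% by the same reckoning. That flask ends with 91% of its starting material and 0.0245% of target.

The earlier runs and the new flask come from a simulation for an exercise, noise included.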